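The numbers in the tables were generated by integration on assumed constants; the scatter is artificial.

I wanted to know when this flask, the theta run carried on to its time limit, holds most intermediate A, and how soon it reaches the level asked for.

the same everywhere: starting material 0.066 M; partner 0.0693 M; second reagent 0.0528 M; third reagent 0.0858 M

| charge | capture agent | remark | time |
|---|---|---|---|
| theta | 6.6 mM | the very flask that is asked about, followed so far |  |
| alpha | 3.3 mM | run made earlier |  |
| flask | 6.60 mM |  | 8.0 h |

theta run (percent of the starting material charged)

| time / min | intermediate A / % | target / % |
|---|---|---|
| 25.0 | 70.9 | 0.1 |
| 40.0 | 78.2 | 0.7 |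
| 60.0 | 81.3 | 0 |
| 90.0 | 82.7 | 0.7 |

alpha run (percent of the starting material charged)

| time / h | intermediate A / % | target / % |
|---|---|---|
| 0.417 | 71.2 | 0.6 |
| 1.33 | 85.0 | 0.6 |
| 3.00 | 85.2 | 1.4 |
| 8.00 | 78.0 | 7.6 |

(standard deviation of a reading: 0.3 percentage points)

- time, not beyond 8.0 h, at which the flask holds most intermediate A
- the amount of intermediate A, in percent of the starting material charged, at that time
- the first time at which intermediate A reaches 42%, in the same percent

- what was read earlier has a scatter of 0.3 percentage points, one standard deviation

I turned the question round. For a late peak, the feed of new intermediate A would have to stay above the drain on it for hours. I read the drain from the two runs, whose capture agent differs. The alpha run stood at 85.0% after 1.33 h, and the theta run at 82.7% after 90.0 min, a gap of 2.3 percentage points. I took that loss as proportional to intermediate A and to capture agent, which gave a capture constant of 6.34 /M/h, a rough reading. At the full charge of capture agent, the drain took 0.0346 /h of the charge.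

Adding this drain to the measured rise gave the feed. It was 0.128 /h between the readings at 40.0 min and 60.0 min, and 0.0626 /h between those at 60.0 min and 90.0 min. So the feed, as I reckoned it, was falling quickly, and it already stood at just 1.81 times the drain. A late peak needed a far slower fall. Continuing the decline as exponential, I set the peak at 1.60 h.

The forecast gave 3.7 h, 83.5% and 0.13 h, later than my peak: “A should therefore peak near 3.5–4 h at about 83.5 %”. The flask gave 1.76 h, 83.7% and 0.117 h.

    starting material + second reagent → side product (k = 4.20 /M/h)
    intermediate A + capture agent → trapped intermediate (k = 5.70 /M/h)
    third reagent + intermediate B → target (k = 5.90 /M/h)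
    second reagent + intermediate A → intermediate B (k = 0.330 /M/h)
    starting material + partner → intermediate A (k = 90.0 /M/h)

My reckoning ran a little early. Of the effects tested on the height of the peak, the largest single one is the consumption of partner: with partner held, the highest amount of intermediate A is 93.0% against 83.7%. Capture is a smaller part of it: the run without that step reaches 88.1%. Treating intermediate A as level at its final amount, I took the decay of capture agent as pseudo-first-order; the constant then gives 8.35% of it left in this flask, against 9.6% computed. In a neighbour flask charged with 0.11 M starting material, the same reckoning on its final intermediate A gives 5.25%, and the computed value is 6.3%.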